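Watch the second substrate.

in all of them: enzyme 5.4 × 10⁻⁴ mol%
- noon: starting material 0.050 M; second substrate 1.5 equiv; protic impurity 0.010 M; run made earlier
- summer: starting material 0.025 M; second substrate 1.5 equiv; protic impurity 0.010 M; run made earlier
- autumn: starting material 0.10 M; second substrate 1.5 equiv; protic impurity 0.010 M; run made earlier
- violet: starting material 0.050 M; second substrate 1.50 equiv; protic impurity 0.0100 M; everything together at the start; time 6.0 min
- green: starting material 0.050 M; second substrate 1.50 equiv (fed, over 4.0 min); protic impurity 0.0100 M; all else is in the flask from the start; the feed brings no volume worth counting; time 6.0 min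
- amber: starting material 0.050 M (fed, over 4.0 min); second substrate 1.50 equiv; protic impurity 0.0100 M; all else is in the flask from the start; the feed brings no volume worth counting; time 6.0 min
- ochre: starting material 0.050 M; second substrate 1.50 equiv (in portions, 5, over 4.0 min); protic impurity 0.0100 M; first portion at the start, last at 4.0 min; time 6.0 min

| run | time / min | target / % | starting material / % |
|---|---|---|---|
| noon | 0.500 | 75.9 | 13.8 |
| noon | 0.833 | 83.8 | 4.5 |
| noon | 1.33 | 85.8 | 1.6 |
| noon | 2.00 | 85.4 | 0.3 |
| noon | 4.00 | 84.0 | 0.8 |
| noon | 6.00 | 82.1 | 0 |
| summer | 0.250 | 31.3 | 59.5 |
| summer | 0.500 | 47.7 | 36.6 |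
| summer | 0.833 | 60.5 | 21.2 |
| summer | 1.33 | 67.9 | 11.1 |
| summer | 2.00 | 72.3 | 4.3 |
| summer | 4.00 | 73.2 | 0.5 |
| autumn | 0.250 | 78.8 | 14.9 |
| autumn | 0.667 | 92.1 | 0.1 |
| autumn | 1.33 | 90.2 | 0.7 |
| autumn | 2.00 | 89.2 | 0.2 |
| autumn | 3.00 | 87.7 | 0.3 |
| autumn | 4.00 | 86.4 | 0 |

(scatter of a reading: 0.3 percentage points)

- the earlier runs were read with a standard deviation of 0.3 percentage points

- the flask that comes out highest in amount of target, in percent of the starting material charged, or "all alike" when all lie within 1.5 percentage points (violet / green / amber / ochre / all alike)
- target at the end, in percent of the starting material charged, violet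
- target at the end, in percent of the starting material charged, green
- target at the end, in percent of the starting material charged, amber
- target at the end, in percent of the starting material charged, ochre

1. The noon run has violet's charges, and its reading at 6.00 min is 82.1% of target, so we set violet there.

2. Now we turn the question round: what must hold for amber to beat violet? In amber the whole second substrate waits while starting material enters over 4.0 min, so we hold what it may lose while waiting against what the target does not need.

3. The noon readings at 1.33 min leave a gap between the charge and target plus starting material. We call this gap the toll, 0.006300 M. It reads 0.006575 M in summer at 4.00 min and 0.007800 M in autumn at 0.667 min, while the charge runs from 0.025 M to 0.10 M. As our own estimate, that leaves about 0.04370 M of the starting material charged in violet and amber to couple, one second substrate each.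

4. The spare second substrate of the charge in violet and amber is that charge minus this need, an estimate of 0.03130 M: what may go elsewhere before second substrate becomes the limiting reagent. Spread over the feed, that is 0.007825 M min⁻¹. Second substrate is not among the readings, so we leave amber unplaced against this line, and it is the line to watch.

5. The forecast names amber, with violet 82.2%, green 77.7%, amber 82.6% and ochre 77.7%. For amber it argues: “the competition ratio doesn't depend on how starting material is dosed”.

The flasks give violet as highest, with violet 82.3%, green 73.9%, amber 66.5% and ochre 74.5%.

    ternary complex → enzyme + target (k = 20100 s⁻¹)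
    starting material + protic impurity → quenched substrate (k = 0.959 M⁻¹ s⁻¹)
    second substrate + starting complex ⇌ ternary complex (K = 120 M⁻¹, k = 4.58 × 10⁶ M⁻¹ s⁻¹)
    starting material + enzyme ⇌ starting complex (K = 6.80 M⁻¹, k = 1.44 × 10⁶ M⁻¹ s⁻¹)
    2 second substrate → homo dimer (k = 0.0895 M⁻¹ s⁻¹)
    second substrate + target → over-reaction product (k = 0.0192 M⁻¹ s⁻¹)

At amber's charge, second substrate has a half-life by homo dimer formation alone of 1.24 min, shorter than amber's 4.0 min feed. At 6.00 min amber holds 0.0197 M of homo dimer, which has taken 0.03940 M of second substrate, 0.008100 M beyond the estimated spare, and 0.149% of the second substrate charged is left. The neighbour of violet with 0.380 equiv of second substrate has, reckoned with the same toll, a spare of −0.02470 M, and at 6.00 min it holds 36.9% of target.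

The readings were computed from invented constants; the scatter is artificial.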